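**Retrosynthetic overview**

1. Last disconnection (key step): the C13'=C14' olefin (side-chain carbons counted C1'–C21' outward from pyrrole C3) goes back to 3-(tetradec-13-enyl)pyrrole-2-carbaldehyde and 1-nonene by cross-metathesis, with the double bond hydrogenated in the same flask.
2. Feature that allows it: C13' and C14' are two ordinary CH2 groups of an unbranched chain without heteroatom or stereocentre, so their bond can be made one oxidation level higher as a C=C of irrelevant geometry; the N1–C2–CHO unit of the pyrrole ring is a vinylogous formamide (non-basic N–H, deactivated C=O), so the free head group should tolerate Ru=CHR and H2/Pd.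
3. The 2-formylpyrrole ring comes from photochemical ring contraction of a 4-alkylpyridine N-oxide (pyridine C2 becomes the CHO carbon, C3 becomes pyrrole C2, C4 with the chain becomes pyrrole C3); C2 and C6 of the N-oxide are equivalent, so only the 3-alkyl-2-formyl pattern can arise.
4. The 4-alkenylpyridine comes from 4-bromopyridine and 1,13-tetradecadiene (mono-hydroboration, B-alkyl Suzuki–Miyaura coupling); the second C=C is saved for the key step.
5. Ring order: the pyridine ring is bought, oxidised at nitrogen and contracted to the pyrrole (the only ring of the target) in step 3; the key step closes no ring.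

Key step: step 4

Remark: 1,13-tetradecadiene, 9-BBN, 4-bromopyridine hydrochloride and 1-nonene are taken as commercial; the target has no stereocentre, and the only stereochemical element on the route is the transient E/Z mixture 9, which hydrogenation erases.

**Step 1**
Reactants: 1 tetradeca-1,13-diene (3 equiv); 2 9-borabicyclo[3.3.1]nonane (9-BBN, 1 equiv); 3 4-bromopyridine hydrochloride (0.8 equiv)
Product: 5 4-(tetradec-13-en-1-yl)pyridine, via B-(tetradec-13-en-1-yl)-9-BBN 4 (not isolated)
Conditions: 9-BBN, THF, 0 °C to rt; then 3, PdCl2(dppf) (3 mol%), 3 M aq NaOH, THF, 65 °C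
Reagents that add atoms: none
Why: Anti-Markovnikov hydroboration of one terminal C=C (the excess diene should keep it at the mono-adduct) followed by B-alkyl Suzuki–Miyaura coupling, in which the hydroxide-activated borate should transmetalate to the 4-pyridyl–Pd(dppf) species faster than β-hydride elimination, forms the pyridine C4–C1' bond and leaves the remote C=C untouched.

**Step 2**
Reactants: 5 4-(tetradec-13-en-1-yl)pyridine
Product: 6 4-(tetradec-13-en-1-yl)pyridine 1-oxide
Conditions: mCPBA (1.05 equiv), CH2Cl2, 0 °C; aq K2CO3 wash
Reagents that add atoms: mCPBA (3-chloroperoxybenzoic acid), OOC(=O)c1cccc(Cl)c1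
Why: Peracid N-oxidation of a pyridine: the nitrogen lone pair is far more nucleophilic towards the peracid than a monosubstituted terminal alkene (Prilezhaev epoxidation is slow there), so one equivalent at 0 °C should oxidise nitrogen only.

**Step 3**
Reactants: 6 4-(tetradec-13-en-1-yl)pyridine 1-oxide
Product: 7 3-(tetradec-13-en-1-yl)-1H-pyrrole-2-carbaldehyde
Conditions: hν (254 nm, quartz), CuSO4·5H2O (2 equiv), MeCN/H2O 3:1, 5 mM, N2, 15 °C; aq Na2EDTA work-up
Reagents that add atoms: none
Why: Copper(II)-assisted photochemical ring contraction of a pyridine N-oxide (N-oxide to oxaziridine/1,2-oxazepine, then Cu-templated reclosure to the 2-formylpyrrole) is an isomerisation that should turn the symmetrical 4-substituted N-oxide into the 3-substituted 2-formylpyrrole only, and the isolated alkene does not absorb at 254 nm.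

**Step 4**
Reactants: 7 3-(tetradec-13-en-1-yl)-1H-pyrrole-2-carbaldehyde; 8 non-1-ene (8 equiv)
Product: 10 3-henicosyl-1H-pyrrole-2-carbaldehyde, via 3-(henicos-13-en-1-yl)-1H-pyrrole-2-carbaldehyde 9 (not isolated)
Conditions: Hoveyda–Grubbs II (3 mol%), 1,4-benzoquinone (10 mol%), CH2Cl2, 40 °C, Ar sweep; then strip volatiles, EtOAc, 5% Pd/C, H2 (1 atm), rt, same flask
Reagents that add atoms: none
Why: The Ru alkylidene shuttles between the two terminal olefins through metallacyclobutanes (Chauvin mechanism), and loss of ethene joins the octylidene unit of 8 to the chain terminus of 7 as the C13'=C14' double bond of 9. The closest known reaction type is cross-metathesis of two unhindered terminal (type I) olefins followed by one-pot heterogeneous hydrogenation. No ring is closed and no stereocentre is created; the E/Z mixture 9 converges on one saturated chain when H2 and Pd/C are admitted. The selectivity needed is cross- over homo-coupling, which the eight-fold excess of cheap 1-nonene should secure (its homodimer is hydrogenated to an easily removed alkane), while benzoquinone suppresses Ru–H double-bond migration that would blur the chain length. Chemoselectivity at the head group rests on the pyrrole N1–C2–CHO unit being a vinylogous formamide: the N–H is non-basic and should not bind Ru, and the deactivated aldehyde and the aromatic ring should be reduced far more slowly than the isolated 1,2-disubstituted alkene at 1 atm H2.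

**Compound list**

1 | tetradeca-1,13-diene | C=CCCCCCCCCCCCC=C | starting material
2 | 9-borabicyclo[3.3.1]nonane (9-BBN) | B1C2CCCC1CCC2 | starting material
3 | 4-bromopyridine hydrochloride | Cl.Brc1ccncc1 | starting material
4 | B-(tetradec-13-en-1-yl)-9-borabicyclo[3.3.1]nonane | C=CCCCCCCCCCCCCB1C2CCCC1CCC2 | intermediate (not isolated)
5 | 4-(tetradec-13-en-1-yl)pyridine | C=CCCCCCCCCCCCCc1ccncc1 | intermediate
6 | 4-(tetradec-13-en-1-yl)pyridine 1-oxide | C=CCCCCCCCCCCCCc1cc[n+]([O-])cc1 | intermediate
7 | 3-(tetradec-13-en-1-yl)-1H-pyrrole-2-carbaldehyde | C=CCCCCCCCCCCCCc1cc[nH]c1C=O | intermediate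
8 | non-1-ene | C=CCCCCCCC | starting material
9 | 3-(henicos-13-en-1-yl)-1H-pyrrole-2-carbaldehyde (E/Z mixture) | CCCCCCCC=CCCCCCCCCCCCCc1cc[nH]c1C=O | intermediate (not isolated)
10 | 3-henicosyl-1H-pyrrole-2-carbaldehyde | CCCCCCCCCCCCCCCCCCCCCc1cc[nH]c1C=O | target

**Step count and risks**

Total steps: 4. Longest linear sequence: 4 (from tetradeca-1,13-diene).

Step 3 is the most likely to fail. The excited N-oxide may lose oxygen to give back the pyridine, may rearrange to pyridone- or hydroxypyridine-type isomers, or the amphiphilic substrate may aggregate and be over-irradiated; the product may also be held back as its copper chelate. The fallback builds the head group from a pyrrole instead of a pyridine and sets out from borane 4 (made from 1 and 2 as in step 1). Suzuki–Miyaura coupling of 4 with commercial 3-bromo-1-(triisopropylsilyl)pyrrole should give 3-(tetradec-13-en-1-yl)-1-(triisopropylsilyl)-1H-pyrrole F1. Fluoride (TBAF, THF) should then free 3-(tetradec-13-en-1-yl)-1H-pyrrole F2. Vilsmeier–Haack formylation (POCl3, DMF, then aq NaOAc) is expected to attack mainly the α-position next to the alkyl group; after chromatographic removal of the 4-alkyl isomer the route is rejoined at 7.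

Step 4 is second. The valuable olefin 7 may homodimerise, a Ru hydride may move the double bond before metathesis and so give chain-length homologues, or the formyl group may be over-reduced during hydrogenation. The fallback makes the same C13'=C14' bond by carbonyl olefination at the pyridine stage and sets out from 5. Ozonolysis (O3, CH2Cl2/MeOH, −78 °C; Me2S) should give 13-(pyridin-4-yl)tridecanal F3. Wittig reaction with octylidenetriphenylphosphorane F4 (from octyltriphenylphosphonium bromide and NaHMDS, THF, −78 °C to rt) should give 4-[(13Z)-henicos-13-en-1-yl]pyridine F5. Hydrogenation (H2, Pd/C) should give 4-henicosylpyridine F6, and mCPBA should give 4-henicosylpyridine 1-oxide F7. Photochemical ring contraction as in step 3 would then rejoin the route at 10.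

Step 1 is third. Double hydroboration of the diene would lead to a bis-pyridyl by-product, and transmetalation may be slowed if the pyridine nitrogen occupies palladium, which leaves room for protodeboronation. The fallback replaces boron by zinc and sets out from 1. Radical anti-Markovnikov addition of HBr (HBr, AIBN cat., hexane, 0 °C, excess diene) should give 14-bromotetradec-1-ene F8. Zinc insertion (Zn dust, I2 cat., DMA, 70 °C) should give (tetradec-13-en-1-yl)zinc bromide F9. Negishi coupling [PdCl2(dppf), THF/DMA, 50 °C] with 4-bromopyridine F10, liberated from 3 with aqueous NaHCO3 just before use, would rejoin the route at 5.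

**Further compounds**

F1 | step 3 | 3-(tetradec-13-en-1-yl)-1-(triisopropylsilyl)-1H-pyrrole | C=CCCCCCCCCCCCCc1ccn([Si](C(C)C)(C(C)C)C(C)C)c1
F2 | step 3 | 3-(tetradec-13-en-1-yl)-1H-pyrrole | C=CCCCCCCCCCCCCc1cc[nH]c1
F3 | step 4 | 13-(pyridin-4-yl)tridecanal | O=CCCCCCCCCCCCCc1ccncc1
F4 | step 4 | octylidenetriphenylphosphorane | CCCCCCCC=P(c1ccccc1)(c1ccccc1)c1ccccc1
F5 | step 4 | 4-[(13Z)-henicos-13-en-1-yl]pyridine | CCCCCCC/C=C\CCCCCCCCCCCCc1ccncc1
F6 | step 4 | 4-henicosylpyridine | CCCCCCCCCCCCCCCCCCCCCc1ccncc1
F7 | step 4 | 4-henicosylpyridine 1-oxide | CCCCCCCCCCCCCCCCCCCCCc1cc[n+]([O-])cc1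
F8 | step 1 | 14-bromotetradec-1-ene | C=CCCCCCCCCCCCCBr
F9 | step 1 | (tetradec-13-en-1-yl)zinc bromide | C=CCCCCCCCCCCCC[Zn]Br
F10 | step 1 | 4-bromopyridine | Brc1ccncc1
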